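Ring D is cut at C13–C16 (vinyl radical cyclisation) and C15–C16 (acetylide addition), ring C at C9–C11 and C8–C14 (butadiene [4+2]), the lactone at C8=C9 (Knoevenagel) and at its C20–O ester bond, and ring A at C1–C10 and C4–C5 ([4+2]).
Forward, ring A is made first, then the lactone ring, ring C and ring D; C6 travels as a dithiolane and is freed in the last step.
The enabling feature is in ring A: C6 (aldehyde) and C20 (CH2–O) are cis one-carbon groups on the adjacent carbons C5 and C10, which is a 5-alkoxybutenolide with C5=C10 as its double bond, while the oxygens on C1 and C3 are 1,3-related as in a 1-acyloxy-3-silyloxy diene that ends in the dimethylated C4.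
Stereochemistry: C5 and C10 come from the (R)-menthyloxy acetal (anti addition), C1 from the endo rule, C3 from axial hydride delivery, C8 and C9 from the face of the spiro lactone left open by ring A, C13 from the geometry of the bridged ring, and C15 from exo-face hydride addition to the enone.

Key step: step 5

Remark: atoms are numbered as in kaurane (C1–C20); Troc = 2,2,2-trichloroethoxycarbonyl, TBS = tert-butyldimethylsilyl; compounds 27, 28 and 29 are carried as mixtures of C15 epimers that converge at enone 30.

Step 1
Reactants: 1 (5R)-5-[(1R,2S,5R)-menthyloxy]furan-2(5H)-one; 2 formaldehyde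
Product: 3 (5R)-3-(hydroxymethyl)-5-[(1R,2S,5R)-menthyloxy]furan-2(5H)-one
Conditions: 37% aq. HCHO, PBu3 (0.2 equiv), THF, 23 °C
Reagents that add atoms: none
Why: Morita–Baylis–Hillman reaction, in which the phosphine adds to the β-carbon, the enolate adds to formaldehyde and elimination returns the butenolide, while the weakly basic catalyst should leave the acetal centre unepimerised.

Step 2
Reactants: 3 hydroxymethyl butenolide
Product: 4 [(5R)-5-[(1R,2S,5R)-menthyloxy]-2-oxo-2,5-dihydrofuran-3-yl]methyl 2,2,2-trichloroethyl carbonate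
Conditions: ClCO2CH2CCl3, pyridine, CH2Cl2, 0 °C
Reagents that add atoms: 2,2,2-trichloroethyl chloroformate, ClC(=O)OCC(Cl)(Cl)Cl
Why: Acylation of the primary alcohol gives a carbonate that withstands heat, BF3/thiol and borane and is later removed by zinc, whereas a benzylic ether would be lost with BF3/thiol and its oxidative removal would endanger the dithiolane.

Step 3
Reactants: 5 3-methylbutan-2-one; 6 ethyl formate
Product: 8 (E)-4-methyl-3-oxopent-1-en-1-yl acetate, via sodium 4-methyl-3-oxopent-1-en-1-olate 7 (not isolated)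
Conditions: NaH, Et2O, 0 → 23 °C; then AcCl, 0 °C
Reagents that add atoms: acetyl chloride, CC(Cl)=O
Why: Claisen formylation at the methyl group (the only side that leads to a stabilised enolate) followed by O-acetylation of the sodium enolate, which should give the (E)-enol acetate.

Step 4
Reactants: 8 acetoxy enone
Product: 9 (E)-3-(tert-butyldimethylsilyloxy)-4-methylpenta-1,3-dien-1-yl acetate
Conditions: TBSOTf, Et3N, Et2O, 0 °C
Reagents that add atoms: tert-butyldimethylsilyl trifluoromethanesulfonate, CC(C)(C)[Si](C)(C)OS(=O)(=O)C(F)(F)F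
Why: Soft enolisation and O-silylation, for which the isopropyl C–H is the only enolisable position, so the dienol silane with the tetrasubstituted terminus is the sole regioisomer.

Step 5
Reactants: 4 butenolide carbonate; 9 diene
Product: 10 ring A cycloadduct (3R,3aR,7S,7aS)-7-acetoxy-5-(tert-butyldimethylsilyloxy)-3-menthyloxy-4,4-dimethyl-7a-(Troc-oxymethyl)-3a,4,7,7a-tetrahydro-2-benzofuran-1(3H)-one
Conditions: 9 (3 equiv), BHT (cat.), toluene, 125 °C, sealed tube
Reagents that add atoms: none
Why: Thermal, concerted but asynchronous [4+2] cycloaddition in which C4 of the diene (the β-carbon of the silyl enol ether and its most nucleophilic terminus) bonds to the butenolide β-carbon C5 ahead of the C1–C10 bond, so the silyloxy group fixes the regiochemistry. The closest known reactions are the Diels–Alder additions of 1,3-dioxygenated dienes to 5-menthyloxyfuran-2(5H)-ones. Ring A closes as a six-membered carbocycle by intermolecular suprafacial addition across C5=C10, which leaves the C20/C6 lactone cis-fused to it. C5 and C10 are set by approach of the diene to the butenolide face anti to the menthyloxy group on C6, and C1 is set by the endo transition state (lactone carbonyl under the diene), which places the (E)-acetoxy group cis to C20. The step needs regio-, face- and endo-selectivity, secured by the C3 silyloxy group, the acetal substituent and the ring-locked lactone carbonyl respectively; its weak point is the fully substituted diene terminus, hence the excess of diene and the high temperature.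

Step 6
Reactants: 10 ring A cycloadduct
Product: 12 C3 alcohol (3R) of the ring A lactone acetal, via 3-ketone 11 (not isolated)
Conditions: TBAF, AcOH, THF, 0 °C; then MeOH, NaBH4, −40 °C
Reagents that add atoms: none
Why: Buffered fluoride cleaves the enol silane to the β-acetoxy ketone without β-elimination, and borohydride reduction then proceeds by axial attack at C3 from the face of H1 and H5, away from the axial C4 methyl, to give the equatorial alcohol cis to the acetate.

Step 7
Reactants: 12 C3 alcohol
Product: 13 C3 tert-butyldimethylsilyl ether of 12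
Conditions: TBSOTf, 2,6-lutidine, CH2Cl2, 0 °C
Reagents that add atoms: tert-butyldimethylsilyl trifluoromethanesulfonate, CC(C)(C)[Si](C)(C)OS(=O)(=O)C(F)(F)F
Why: Silylation of the hindered secondary alcohol with the silyl triflate gives an ether that, flanked by the gem-dimethyl carbon, should outlast the Lewis acid, borane, zinc and both later cycloadditions.

Step 8
Reactants: 13 silyl ether
Product: 14 ring A carboxylic acid with C6 as 1,3-dithiolane
Conditions: HS(CH2)2SH, BF3·OEt2, CH2Cl2, −20 → 0 °C
Reagents that add atoms: ethane-1,2-dithiol, SCCS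
Why: Lewis acid transthioacetalisation of the lactone acetal (a pseudo ester) is driven by irreversible dithiolane formation and so opens the ring, leaving C6 as a protected aldehyde and C20 as a free carboxylic acid with release of menthol.

Step 9
Reactants: 14 carboxylic acid
Product: 15 C20 primary alcohol
Conditions: BH3·THF, THF, 0 → 23 °C; then MeOH
Reagents that add atoms: none
Why: Borane reduction of a carboxylic acid through its acyloxyborane is much faster than attack on the acetate or the carbonate, so only C20 is taken to the alcohol.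

Step 10
Reactants: 16 2,2-dimethyl-1,3-dioxane-4,6-dione (Meldrum's acid); 17 ethanethiol
Product: 18 3-(ethylsulfanyl)-3-oxopropanoic acid
Conditions: toluene, 90 °C, sealed tube
Reagents that add atoms: none
Why: Thermal acyl transfer from Meldrum's acid to the thiol with loss of acetone is the standard preparation of malonic acid half thioesters.

Step 11
Reactants: 15 C20 alcohol; 18 malonic half thioester
Product: 19 C20 O-malonyl ester (S-ethyl thioester terminus)
Conditions: DCC, CH2Cl2, 0 → 23 °C
Reagents that add atoms: none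
Why: Carbodiimide esterification of the neopentyl alcohol (through the acylketene of the malonic half acid) runs without base, so neither the C1 acetate nor the C9 carbonate should migrate to the free hydroxyl.

Step 12
Reactants: 19 malonyl ester carbonate
Product: 20 C9 primary alcohol
Conditions: Zn, AcOH, THF, 23 °C
Reagents that add atoms: none
Why: Reductive fragmentation of the trichloroethyl carbonate by zinc (β-elimination, then loss of CO2) frees the C9 alcohol while acetate, thioester, silyl ether and dithiolane are inert, and the crude alcohol is oxidised at once to forestall acyl migration between the two hydroxymethyl groups on C10.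

Step 13
Reactants: 20 C9 alcohol
Product: 21 C9 aldehyde
Conditions: Dess–Martin periodinane, CH2Cl2, 0 → 23 °C
Reagents that add atoms: none
Why: Dess–Martin oxidation of the neopentyl alcohol under anhydrous conditions spares the dithiolane and avoids activated-DMSO reagents, which could sulfenylate the malonyl CH2.

Step 14
Reactants: 21 C9 aldehyde
Product: 22 spiro α-alkylidene lactone (C8=C9) with the thioester on C8
Conditions: piperidinium acetate (0.1 equiv), 4 Å MS, benzene, 40 °C
Reagents that add atoms: none
Why: Intramolecular Knoevenagel condensation of the malonyl CH2 (C8) with the non-enolisable aldehyde (C9) closes the six-membered lactone ring and dehydrates to the conjugated alkylidene.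

Step 15
Reactants: 22 alkylidene lactone; 23 buta-1,3-diene
Product: 24 cyclohexene-fused lactone thioester (rings A and C plus lactone)
Conditions: butadiene (excess), ZnCl2, CH2Cl2, −20 → 23 °C, sealed tube
Reagents that add atoms: none
Why: Diels–Alder reaction of the doubly activated alkylidene, chelated by ZnCl2 through the lactone and thioester carbonyls, forms C9–C11 and C8–C14 suprafacially and should occur on the lactone face flanked by the C1 acetate, away from C5 with its dithiolane, which sets C9 and the quaternary C8 and leaves the C12=C13 alkene.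

Step 16
Reactants: 24 thioester
Product: 25 C15 aldehyde
Conditions: Et3SiH, 10% Pd/C, acetone, 23 °C
Reagents that add atoms: none
Why: Fukuyama reduction converts the thioester selectively into the aldehyde and leaves lactone, acetate and the ring alkene alone.

Step 17
Reactants: 25 C15 aldehyde; 26 ethynylmagnesium bromide
Product: 27 C15 propargylic alcohol (both C15 epimers)
Conditions: HC≡CMgBr, THF, −78 °C; then aq. NH4Cl
Reagents that add atoms: none
Why: 1,2-Addition of the acetylide to the non-enolisable aldehyde at low temperature is faster than attack on the lactone or the acetate, and the C15 configuration is deliberately left uncontrolled because it is reset in steps 19 and 20.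

Step 18
Reactants: 27 propargylic alcohol
Product: 29 15-hydroxy-16-methylene bicyclo[3.2.1]octane compound (C15 epimers), via C17-tributylstannyl alkene 28 (not isolated)
Conditions: Bu3SnH, AIBN, benzene, 80 °C; then PPTS, CH2Cl2, 23 °C
Reagents that add atoms: none
Why: Stork-type stannyl radical cyclisation, in which Bu3Sn• adds to the alkyne terminus C17, the C16 vinyl radical closes 5-exo-trig onto C13 (kept kinetic by a high stannane concentration), the C12 radical is reduced and protodestannylation leaves the exocyclic methylene; C13 can only form with the two-carbon bridge cis across ring C.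

Step 19
Reactants: 29 allylic alcohols
Product: 30 15-oxo-16-methylene enone
Conditions: (COCl)2, DMSO, CH2Cl2, −78 °C; then Et3N, −78 → 0 °C
Reagents that add atoms: none
Why: Swern oxidation, which tolerates the dithiolane, merges both C15 epimers into the single α-methylene ketone.

Step 20
Reactants: 30 enone
Product: 31 (15R)-allylic alcohol
Conditions: NaBH4, CeCl3·7H2O, MeOH, −78 °C
Reagents that add atoms: none
Why: Luche 1,2-reduction, in which hydride should enter from the exo face of the bicyclo[3.2.1]octenone (the side of the one-carbon bridge C14), as with norbornan-2-one-type ketones, to give the endo 15R alcohol.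

Step 21
Reactants: 31 silyl ether
Product: 32 3,15-diol with C6 still as dithiolane
Conditions: HF·pyridine, THF, 0 → 23 °C
Reagents that add atoms: none
Why: Fluoride cleavage of the hindered silyl ether under mildly acidic, non-basic conditions, so the C1 acetate should not migrate to O3 and the allylic alcohol should not ionise.

Step 22
Reactants: 32 dithiolane diol
Product: 33 CNP0536233.1
Conditions: MeI, CaCO3, MeCN–H2O (4:1), 45 °C
Reagents that add atoms: water, O
Why: S-Methylation turns the dithiolane into a leaving group and buffered hydrolysis releases the C6 aldehyde last, under neutral conditions that preserve the allylic alcohol, the acetate, the lactone and the C5 stereocentre.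

Compound list
1 | (5R)-5-[(1R,2S,5R)-menthyloxy]furan-2(5H)-one | O=C1O[C@@H](O[C@@H]2C[C@H](C)CC[C@H]2C(C)C)C=C1 | starting material
2 | formaldehyde | C=O | starting material
3 | (5R)-3-(hydroxymethyl)-5-[(1R,2S,5R)-menthyloxy]furan-2(5H)-one | O=C1O[C@@H](O[C@@H]2C[C@H](C)CC[C@H]2C(C)C)C=C1CO | intermediate
4 | [(5R)-5-[(1R,2S,5R)-menthyloxy]-2-oxo-2,5-dihydrofuran-3-yl]methyl 2,2,2-trichloroethyl carbonate | O=C1O[C@@H](O[C@@H]2C[C@H](C)CC[C@H]2C(C)C)C=C1COC(=O)OCC(Cl)(Cl)Cl | intermediate
5 | 3-methylbutan-2-one | CC(C)C(C)=O | starting material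
6 | ethyl formate | CCOC=O | starting material
7 | sodium (E)-4-methyl-3-oxopent-1-en-1-olate (not isolated) | CC(C)C(=O)/C=C/[O-].[Na+] | intermediate
8 | (E)-4-methyl-3-oxopent-1-en-1-yl acetate | CC(=O)O/C=C/C(=O)C(C)C | intermediate
9 | (E)-3-(tert-butyldimethylsilyloxy)-4-methylpenta-1,3-dien-1-yl acetate | CC(=O)O/C=C/C(O[Si](C)(C)C(C)(C)C)=C(C)C | intermediate
10 | (3R,3aR,7S,7aS)-7-acetoxy-5-(tert-butyldimethylsilyloxy)-3-[(1R,2S,5R)-menthyloxy]-4,4-dimethyl-7a-{[(2,2,2-trichloroethoxy)carbonyl]oxymethyl}-3a,4,7,7a-tetrahydro-2-benzofuran-1(3H)-one (ring A; C1 acetate, C2=C3 enol silane, C20 lactone carbonyl, C6 acetal carbon, C9 on C10) | O=C1O[C@@H](O[C@@H]3C[C@H](C)CC[C@H]3C(C)C)[C@@H]2C(C)(C)C(O[Si](C)(C)C(C)(C)C)=C[C@H](OC(C)=O)[C@]12COC(=O)OCC(Cl)(Cl)Cl | intermediate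
11 | C3 ketone of 10 (β-acetoxy ketone; not isolated) | O=C1O[C@@H](O[C@@H]3C[C@H](C)CC[C@H]3C(C)C)[C@@H]2C(C)(C)C(=O)C[C@H](OC(C)=O)[C@]12COC(=O)OCC(Cl)(Cl)Cl | intermediate
12 | (3R)-C3 alcohol of the ring A lactone acetal; hydroxyl cis to the C1 acetate and to C20 | O=C1O[C@@H](O[C@@H]3C[C@H](C)CC[C@H]3C(C)C)[C@@H]2C(C)(C)[C@H](O)C[C@H](OC(C)=O)[C@]12COC(=O)OCC(Cl)(Cl)Cl | intermediate
13 | C3 tert-butyldimethylsilyl ether of 12 | O=C1O[C@@H](O[C@@H]3C[C@H](C)CC[C@H]3C(C)C)[C@@H]2C(C)(C)[C@H](O[Si](C)(C)C(C)(C)C)C[C@H](OC(C)=O)[C@]12COC(=O)OCC(Cl)(Cl)Cl | intermediate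
14 | ring A acid: C10 bears CO2H (C20) and CH2OTroc (C9), C1 acetate, C3 OTBS, C4 gem-dimethyl, C5 1,3-dithiolan-2-yl (C6); acetate, silyl ether, C20 and C6 on one face | OC(=O)[C@@]1(COC(=O)OCC(Cl)(Cl)Cl)[C@@H](OC(C)=O)C[C@@H](O[Si](C)(C)C(C)(C)C)C(C)(C)[C@H]1C2SCCS2 | intermediate
15 | C20 primary alcohol corresponding to 14 | OC[C@@]1(COC(=O)OCC(Cl)(Cl)Cl)[C@@H](OC(C)=O)C[C@@H](O[Si](C)(C)C(C)(C)C)C(C)(C)[C@H]1C2SCCS2 | intermediate
16 | 2,2-dimethyl-1,3-dioxane-4,6-dione (Meldrum's acid) | CC1(C)OC(=O)CC(=O)O1 | starting material
17 | ethanethiol | CCS | starting material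
18 | 3-(ethylsulfanyl)-3-oxopropanoic acid | CCSC(=O)CC(O)=O | intermediate
19 | C20 ester of 15 with 18 (O-malonyl ester, S-ethyl thioester terminus; C9 still OTroc) | CCSC(=O)CC(=O)OC[C@@]1(COC(=O)OCC(Cl)(Cl)Cl)[C@@H](OC(C)=O)C[C@@H](O[Si](C)(C)C(C)(C)C)C(C)(C)[C@H]1C2SCCS2 | intermediate
20 | C9 alcohol from 19 | CCSC(=O)CC(=O)OC[C@@]1(CO)[C@@H](OC(C)=O)C[C@@H](O[Si](C)(C)C(C)(C)C)C(C)(C)[C@H]1C2SCCS2 | intermediate
21 | C9 aldehyde from 20 | CCSC(=O)CC(=O)OC[C@@]1(C=O)[C@@H](OC(C)=O)C[C@@H](O[Si](C)(C)C(C)(C)C)C(C)(C)[C@H]1C2SCCS2 | intermediate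
22 | spiro lactone: 2-oxo-5,6-dihydro-2H-pyran with C8=C9, S-ethyl carbothioate on C8, spiro at C10 to ring A | CCSC(=O)C1=C[C@]2(COC1=O)[C@@H](OC(C)=O)C[C@@H](O[Si](C)(C)C(C)(C)C)C(C)(C)[C@H]2C3SCCS3 | intermediate
23 | buta-1,3-diene | C=CC=C | starting material
24 | butadiene adduct: ring C cyclohexene (C12=C13) fused at C8–C9 to the lactone, thioester on C8; C11 and C14 on the lactone face of C1 | C1=CC[C@@H]2[C@@](C1)(C(=O)SCC)C(=O)OC[C@]23[C@@H](OC(C)=O)C[C@@H](O[Si](C)(C)C(C)(C)C)C(C)(C)[C@H]3C4SCCS4 | intermediate
25 | C15 aldehyde from 24 | C1=CC[C@@H]2[C@@](C1)(C=O)C(=O)OC[C@]23[C@@H](OC(C)=O)C[C@@H](O[Si](C)(C)C(C)(C)C)C(C)(C)[C@H]3C4SCCS4 | intermediate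
26 | ethynylmagnesium bromide | C#C[Mg]Br | starting material
27 | C15 propargylic alcohol, C8–CH(OH)–C≡CH (C15 epimers) | C1=CC[C@@H]2[C@@](C1)(C(O)C#C)C(=O)OC[C@]23[C@@H](OC(C)=O)C[C@@H](O[Si](C)(C)C(C)(C)C)C(C)(C)[C@H]3C4SCCS4 | intermediate
28 | cyclised C17-tributylstannyl alkene (C15 epimers; not isolated) | CCCC[Sn](CCCC)(CCCC)C=C1[C@@H]2CC[C@@H]3[C@](C2)(C(=O)OC[C@]32[C@@H](OC(C)=O)C[C@@H](O[Si](C)(C)C(C)(C)C)C(C)(C)[C@H]2C4SCCS4)C1O | intermediate
29 | tetracyclic 15-hydroxy-16-ene (C15 epimers), 3-OTBS, C6 dithiolane | C=C1[C@@H]2CC[C@@H]3[C@](C2)(C(=O)OC[C@]32[C@@H](OC(C)=O)C[C@@H](O[Si](C)(C)C(C)(C)C)C(C)(C)[C@H]2C4SCCS4)C1O | intermediate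
30 | 15-oxo-16-ene enone, 3-OTBS, C6 dithiolane | C=C1[C@@H]2CC[C@@H]3[C@](C2)(C(=O)OC[C@]32[C@@H](OC(C)=O)C[C@@H](O[Si](C)(C)C(C)(C)C)C(C)(C)[C@H]2C4SCCS4)C1=O | intermediate
31 | (15R)-15-hydroxy-16-ene, 3-OTBS, C6 dithiolane | C=C1[C@@H]2CC[C@@H]3[C@](C2)(C(=O)OC[C@]32[C@@H](OC(C)=O)C[C@@H](O[Si](C)(C)C(C)(C)C)C(C)(C)[C@H]2C4SCCS4)[C@@H]1O | intermediate
32 | 3,15-diol with C6 as 1,3-dithiolane | C=C1[C@@H]2CC[C@@H]3[C@](C2)(C(=O)OC[C@]32[C@@H](OC(C)=O)C[C@@H](O)C(C)(C)[C@H]2C4SCCS4)[C@@H]1O | intermediate
33 | CNP0536233.1, (1S,3R,5R,8S,9S,10S,13R,15R)-1-acetoxy-3,15-dihydroxy-6-oxo-6,7-secokaur-16-en-7,20-olide (kaurane numbering) | C=C1[C@@H]2CC[C@@H]3[C@](C2)(C(=O)OC[C@]32[C@@H](OC(C)=O)C[C@@H](O)C(C)(C)[C@H]2C=O)[C@@H]1O | target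

Total step count: 22. Longest linear sequence: 19 steps (steps 1, 2, 5–9, 11–22, from compound 1).

Steps most likely to fail

Step 5. The cycloaddition may be too slow: the diene must adopt an s-cis conformation with one C4 methyl pointing inward, and each new bond ends at a fully substituted carbon, so diene decomposition or erosion of the endo preference can outrun product formation. The fallback sets out from 4 and 9 and assembles the ring by two polar conjugate additions instead of one pericyclic event. With a catalytic silyl triflate (TBSOTf, CH2Cl2, −78 °C), 9 reacts as a silyl enol ether in a Mukaiyama–Michael addition to C5 of 4, anti to the menthyloxy group, to give the lactone silyl ketene acetal F1. F1 closes in the same flask by Michael addition of C10 to the silyl-activated acetoxy enone through a chair with the acetoxy group equatorial, which regenerates the C2=C3 enol silane and the catalyst and rejoins the route at 10.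

Step 15. The facial selectivity may be poor, since addition of butadiene from the C5 side of the spiro lactone gives the C8,C9 bis-epimer, and the neopentyl β-carbon may make the addition sluggish. The fallback sets out from 22 and hands stereocontrol from the substrate to a reagent: the cycloaddition is run with a chiral Lewis acid, the triflimide-activated o-tolyl oxazaborolidine derived from diphenylprolinol, with both enantiomers tried to find the matched case. It returns at 24 and makes no new compound.

Step 8. Acetal exchange at a carbon flanked by two quaternary centres may be slow, and prolonged exposure to BF3 may then cost the silyl ether. The fallback sets out from 12, before silylation. Aqueous trifluoroacetic acid in THF hydrolyses the menthyl acetal to the hydroxy lactone F2, a masked aldehyde acid. F2 reacts with ethane-1,2-dithiol under the much milder Zn(OTf)2 to give the hydroxy acid dithiolane F3. Silylation with excess TBSOTf and 2,6-lutidine gives the silyl ether silyl ester F4, whose silyl ester is cleaved on aqueous acetic acid work-up, and the route is rejoined at 14.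

Further compounds
F1 | step 5 | lactone silyl ketene acetal from Mukaiyama–Michael addition of 9 to 4 (C4–C5 bond formed, acetoxy enone side chain) | [C@@H]1(O[C@@H]2C[C@H](C)CC[C@H]2C(C)C)OC(O[Si](C)(C)C(C)(C)C)=C(COC(=O)OCC(Cl)(Cl)Cl)[C@H]1C(C)(C)C(=O)/C=C/OC(C)=O
F2 | step 8 | hydroxy lactone (lactol at C6) from 12, 3-OH free | O=C1OC(O)[C@@H]2C(C)(C)[C@H](O)C[C@H](OC(C)=O)[C@]12COC(=O)OCC(Cl)(Cl)Cl
F3 | step 8 | 3-hydroxy ring A acid with C6 as 1,3-dithiolane | OC(=O)[C@@]1(COC(=O)OCC(Cl)(Cl)Cl)[C@@H](OC(C)=O)C[C@@H](O)C(C)(C)[C@H]1C2SCCS2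
F4 | step 8 | tert-butyldimethylsilyl ester of 14 (3-OTBS, C20 silyl ester) | CC(C)(C)[Si](C)(C)OC(=O)[C@@]1(COC(=O)OCC(Cl)(Cl)Cl)[C@@H](OC(C)=O)C[C@@H](O[Si](C)(C)C(C)(C)C)C(C)(C)[C@H]1C2SCCS2
F0 | step 15 | none | none
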